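Write the balance of the protic impurity first, because it is the reagent charged in the smaller amount: whatever of it goes ends up as quenched reagent, one dissolved gas spent for each.

| setting | beta | gamma | epsilon | south-east | south |
|---|---|---|---|---|---|
| solid substrate | 0.047 M | 0.061 M | 0.087 M | 0.087 M | 0.060 M |
| gas phase | 12 mM (held) | 12 mM (held) | 12 mM (held) | 12 mM (held) | 12 mM (held) |
| protic impurity | 4.35 mM | 4.35 mM | 2.1 mM | 4.35 mM | 1.50 mM |
| remark | run made earlier | run made earlier | run made earlier |  |  |
| time |  |  |  | 2.5 min | 2.5 min |

- beta (time / s: target / %, side product / %, solid substrate / %): 20.0: 2.4, 2.3, 89.8; 40.0: 9.0, 6.0, 80.5; 60.0: 14.5, 9.5, 71.1; 80.0: 20.5, 13.8, 63.0; 120: 31.6, 20.4, 43.3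
- gamma (time / s: target / %, side product / %, solid substrate / %): 10.0: 1.3, 0.3, 95.8; 15.0: 1.2, 2.2, 93.8; 30.0: 4.7, 3.4, 88.9; 60.0: 12.0, 7.3, 78.6; 120: 24.6, 16.2, 57.4
- epsilon (time / s: target / %, side product / %, solid substrate / %): 10.0: 0.2, 0.9, 98.2; 15.0: 0.9, 0.9, 95.8; 30.0: 3.0, 3.3, 92.9; 60.0: 7.5, 4.8, 85.2; 120: 17.9, 10.7, 69.9

(each reading ± 0.5 percentage points)

- which one finishes higher in share of target in all that became target or side product ("neither" within 2 percentage points) (south-east / south / neither)
- share of target in all that became target or side product, south-east
- share of target in all that became target or side product, south

- as a solid, counted per litre of solution: solid substrate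
- at the start none of the gas is dissolved
- steps thought possible: gas phase <-> dissolved gas; starting material + dissolved gas -> target; starting material -> side product; solid substrate <-> starting material; dissolved gas + protic impurity -> quenched reagent
- at the start none of the solid substrate is in solution
- what has only dissolved of solid substrate counts as not reacted

The bench rule says to take that amount off the target, as if each impurity took one unit of target and left it to become side product. Divide the impurity by the solid substrate charged: south gives 2.50%, this impurity share, and south-east gives 5.00%. The share of target is counted on what has reacted, not on the charge, so the rule's cost is the impurity share divided by the fraction of the charge reacted. Beta at 120 s has 24.4 mM in target and side product and epsilon 24.9 mM, so take that amount as independent of loading and growing with time: scaled to 2.5 min, beta's amount is 35.1% of south-east's charge and 50.9% of south's. At full price, south-east would lag south by 9.3 percentage points in the share of target (the selectivity), over the margin of 2 points.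

But the rule treats the gas as a fixed dose, and here the gas phase is held at 12 mM. So test the price on the runs. At 120 s, beta has a full-price cost of 17.8% and target share 60.8%, while epsilon has 8.44% and 62.6%. That reads as a part of the full price paid of 0.194, a rough reading, since the two runs differ in loading too and each value carries a scatter of 0.5 points. South would clear the margin from 0.215 of the full price, and the reading lies just below that. My own reckoning is a gap of 1.8 points, so neither, but narrowly.

The forecast also said neither, with 61% for south-east and 62.5% for south, on the ground that “The impurity acts only modestly, by scavenging dissolved gas early”.

    gas phase ⇌ dissolved gas, rate k1*(csat - [dissolved gas]) (kL = 0.115 s⁻¹)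
    starting material + dissolved gas → target (k = 6.56 L mol⁻¹ s⁻¹)
    starting material → side product (k = 0.0421 s⁻¹)
    solid substrate ⇌ starting material, rate k4*(cs4 - [starting material]) while solid is left; crystals form when [starting material] > cs4 (solubility = 7.40 mM, k = 0.0399 s⁻¹)
    dissolved gas + protic impurity → quenched reagent (k = 7.94 L mol⁻¹ s⁻¹)

The flasks give neither: 61.4% for south-east and 61.8% for south, a gap of 0.40 points. In south at 2.50 min, quenched reagent stands at 2.50% of the charge, matching the impurity share of 2.50%, while the target step uses starting material 1.7 times as fast as the side step, a share of 62.7%.

Now take one more flask, like south but with 9.0 × 10⁻⁴ M of impurity. Its impurity share is 1.50%, so at the same reacted fraction of 50.9% full price allows a gain over south of 2 points, and the part read from the runs allows 0.38 points. The flask gives 61.9%.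

All runs are simulated from invented constants; noise was put on by code.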